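**Retrosynthetic overview**

- Feature: ring A is a benzoate with oxygen on C2 and C4 and the C12 chain on C6, so its carboxyl carbon and C1–C6 map onto C1–C7 of a 3,5,7-triketo ester; the carboxyl is esterified by the secondary carbinol C4 of the ring B undecyl chain and sits between the C2 hydroxyl and the C6 alkyl group.
- Target ⇒ hydrogenolysis of the two ring B benzyl ethers and methylation of the C4 hydroxyl of ring A ⇒ 2,4-dihydroxybenzoate ester.
- Ring A (C1–C6 bond) and the ester C–O bond ⇒ diketo-dioxinone + ring B carbinol, joined in one pot by acyl ketene capture, aldol closure and aromatisation; ring A is the only ring built and is formed last, ring B is bought as an aryl bromide.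
- Diketo-dioxinone ⇒ dianion of the acetyl-dioxinone + imidazolide of (R)-10-acetoxytridecanoic acid; the acid comes from (R)-2-propyloxirane and a non-8-enyl Grignard reagent by acetylation and alkene cleavage.
- Ring B carbinol ⇒ (R)-2-propyloxirane + hex-5-enyl Grignard reagent, then 9-BBN hydroboration and Suzuki coupling with 1,3-bis(benzyloxy)-5-bromobenzene.

Key step: step 8

Remark on the chemistry: the 1,3-dicarbonyl compounds of the route (diketo-dioxinone, triketo ester, aldol adduct) are drawn as single tautomers although each should exist as a tautomeric mixture; the aldol adduct should form as a mixture of epimers at its ring carbinol carbon, which is lost on dehydration.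

**Route**

Step 1
Reactants: 1 9-bromonon-1-ene; 2 (R)-2-propyloxirane
Product: 4 (R)-tetradec-13-en-4-ol, via non-8-enylmagnesium bromide 3 (not isolated)
Conditions: Mg, THF, rt to 40 °C; then CuBr·SMe2 (10 mol %), 2, THF, −30 to 0 °C; dilute aq. HCl
Reagents that add atoms: none
Why: Copper-catalysed Grignard opening of a terminal epoxide is an SN2 attack at the unsubstituted CH2, so the C–O stereocentre of 2 is not touched and stays R in 4, because the former ring CH2 keeps its CIP rank as the long chain.

Step 2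
Reactants: 4 (R)-tetradec-13-en-4-ol
Product: 5 (R)-tetradec-13-en-4-yl acetate
Conditions: Ac2O, pyridine, DMAP (cat.), CH2Cl2, 0 °C to rt
Reagents that add atoms: acetic anhydride, CC(=O)OC(C)=O
Why: DMAP-catalysed acetylation of a secondary alcohol is a nucleophilic acyl substitution at the anhydride and breaks no bond at the stereocentre.

Step 3
Reactants: 5 (R)-tetradec-13-en-4-yl acetate
Product: 6 (R)-10-acetoxytridecanoic acid
Conditions: RuCl3 hydrate (2 mol %), NaIO4 (4.5 equiv), MeCN/EtOAc/H2O, rt
Reagents that add atoms: sodium periodate, [Na+].[O-]I(=O)(=O)=O; water, O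
Why: Ruthenium tetroxide RuO4, regenerated by periodate (Sharpless oxidative cleavage), should cut the terminal alkene to the carboxylic acid with loss of the terminal carbon, while the secondary acetate and the saturated chain are inert.

Step 4
Reactants: 7 2,2,6-trimethyl-4H-1,3-dioxin-4-one
Product: 9 2,2-dimethyl-6-(2-oxopropyl)-4H-1,3-dioxin-4-one, via lithium dienolate 8 (not isolated)
Conditions: LiN(SiMe3)2 (1 equiv per 7), THF, −78 °C; AcCl (0.5 equiv), −78 °C; dilute aq. HCl
Reagents that add atoms: acetyl chloride, CC(Cl)=O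
Why: Deprotonation of the C6 methyl group gives the vinylogous ester dienolate, which undergoes Claisen-type C-acylation at its terminal carbon; half an equivalent of acetyl chloride is used because the more acidic product consumes a second equivalent of dienolate.

Step 5
Reactants: 6 (R)-10-acetoxytridecanoic acid; 9 2,2-dimethyl-6-(2-oxopropyl)-4H-1,3-dioxin-4-one
Product: 12 (13R)-1-(2,2-dimethyl-4-oxo-4H-1,3-dioxin-6-yl)-2,4-dioxohexadecan-13-yl acetate, via acyl imidazolide 10 (not isolated), via dilithium dianion 11 (not isolated)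
Conditions: 6, 1,1'-carbonyldiimidazole, THF, rt; separately 9 (3 equiv), LiN(i-Pr)2 (6 equiv), THF, −78 °C, then Et2Zn (3 equiv), −78 to −20 °C; imidazolide solution added, −78 to −10 °C; dilute aq. HCl
Reagents that add atoms: none
Why: Claisen condensation of a β-dicarbonyl dianion (Harris-type γ-acylation) takes place at the terminal, last-formed carbanion; the acyl imidazolide is far more electrophilic than the remote secondary acetate, zinc transmetallation should limit proton transfer and O-acylation, and the excess dianion absorbs the imidazole N–H and the acidity of the product.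

Step 6
Reactants: 13 6-bromohex-1-ene; 2 (R)-2-propyloxirane
Product: 15 (R)-undec-10-en-4-ol, via hex-5-enylmagnesium bromide 14 (not isolated)
Conditions: Mg, THF, rt to 40 °C; then CuBr·SMe2 (10 mol %), 2, THF, −30 to 0 °C; dilute aq. HCl
Reagents that add atoms: none
Why: The same copper-catalysed SN2 opening of the epoxide at its CH2 terminus by a Grignard reagent as in step 1, so the R configuration of 2 is carried into the carbinol.

Step 7
Reactants: 15 (R)-undec-10-en-4-ol; 16 1,3-bis(benzyloxy)-5-bromobenzene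
Product: 18 (R)-11-[3,5-bis(benzyloxy)phenyl]undecan-4-ol, via alkyl-9-BBN borinate 17 (not isolated)
Conditions: 9-BBN dimer (1.25 equiv), THF, 0 °C to rt; then 16, Pd(dppf)Cl2·CH2Cl2 (5 mol %), aq. K3PO4, DMF, 60 °C
Reagents that add atoms: none
Why: Anti-Markovnikov hydroboration puts boron on the terminal carbon and B-alkyl Suzuki–Miyaura coupling joins it to the aryl bromide; the excess 9-BBN caps the free hydroxyl as a borinate that the aqueous base hydrolyses, and the stereocentre is not involved.

Step 8
Reactants: 12 (13R)-1-(2,2-dimethyl-4-oxo-4H-1,3-dioxin-6-yl)-2,4-dioxohexadecan-13-yl acetate; 18 (R)-11-[3,5-bis(benzyloxy)phenyl]undecan-4-ol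
Product: 22 (R)-11-[3,5-bis(benzyloxy)phenyl]undecan-4-yl 6-[(R)-9-acetoxydodecyl]-2,4-dihydroxybenzoate, via acyl ketene 19 (not isolated), via triketo ester 20 (not isolated), via aldol adduct 21 (not isolated)
Conditions: 12 (1.1 equiv), 18 (1.0 equiv), toluene, 110 °C, N2 stream; cool, Et3N (1 equiv), CH2Cl2, rt; then HCl in 1,4-dioxane (excess), rt
Reagents that add atoms: none
Why: Heating 12 should expel acetone by a retro-hetero-Diels–Alder reaction to give acyl ketene 19, which the hydroxyl of 18 adds to by O–H addition without breaking the carbinol C–O bond, so the R configuration is retained in the 3,5,7-triketo ester 20. Et3N then enolises 20 at C2, the carbon between the ester and the C3 ketone, and this carbon attacks the C7 ketone in a 6-(enolexo)-exo-trig aldol that forms the C1–C6 bond of ring A (adduct 21); acid-promoted loss of water and enolisation of the two remaining ring ketones give the aromatic ring. The closest known reaction type is the thermolysis of 2,2-dimethyl-1,3-dioxin-4-ones to acyl ketenes with capture by alcohols, followed by base-mediated aldol aromatisation of the triketo ester to a resorcylate, a biomimetic polyketide cyclisation. No new stereocentre remains in 22, since the carbinol carbon created in 21 is lost on dehydration. Two selectivities are needed: capture of the ketene by the alcohol rather than by the C5 enol oxygen of its own chain (which would give a 4-hydroxy-2-pyranone), secured by running the thermolysis concentrated with 18 present from the start, and C–C closure from C2 rather than closure through oxygen, secured by the higher acidity of C2 under a mild amine base, with acid added only after the aldol. The ester, which in the finished arene lies between two ortho substituents, is formed while its acyl partner is still an unhindered ketene, and the acetate and benzyl ethers are inert to heat, Et3N and anhydrous HCl.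

Step 9
Reactants: 22 (R)-11-[3,5-bis(benzyloxy)phenyl]undecan-4-yl 6-[(R)-9-acetoxydodecyl]-2,4-dihydroxybenzoate
Product: 23 (R)-11-[3,5-bis(benzyloxy)phenyl]undecan-4-yl 6-[(R)-9-acetoxydodecyl]-2-hydroxy-4-methoxybenzoate
Conditions: MeI (1.1 equiv), K2CO3 (1.2 equiv), acetone, rt
Reagents that add atoms: iodomethane, CI
Why: Williamson etherification should be selective because the C2 hydroxyl is held in a hydrogen bond to the ester carbonyl and shielded by it, whereas the C4 hydroxyl, para to the ester and the more acidic one, is deprotonated and methylated; one equivalent of iodomethane limits double methylation and the acetate is stable in acetone.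

Step 10
Reactants: 23 (R)-11-[3,5-bis(benzyloxy)phenyl]undecan-4-yl 6-[(R)-9-acetoxydodecyl]-2-hydroxy-4-methoxybenzoate
Product: 24 5'-methoxy-integracin A, (R)-11-(3,5-dihydroxyphenyl)undecan-4-yl 6-[(R)-9-acetoxydodecyl]-2-hydroxy-4-methoxybenzoate
Conditions: H2 (1 atm), Pd/C (10 %), EtOAc, rt
Reagents that add atoms: none
Why: Catalytic hydrogenolysis cleaves the two benzyl aryl ethers, while the non-benzylic benzoate ester, the acetate, the methyl ether and both stereocentres are not affected.

**Compound list**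

1 | 9-bromonon-1-ene | C=CCCCCCCCBr | starting material
2 | (R)-2-propyloxirane | CCC[C@@H]1CO1 | starting material
3 | non-8-enylmagnesium bromide | C=CCCCCCCC[Mg]Br | intermediate
4 | (R)-tetradec-13-en-4-ol | CCC[C@@H](O)CCCCCCCCC=C | intermediate
5 | (R)-tetradec-13-en-4-yl acetate | CCC[C@@H](OC(C)=O)CCCCCCCCC=C | intermediate
6 | (R)-10-acetoxytridecanoic acid | CCC[C@@H](OC(C)=O)CCCCCCCCC(=O)O | intermediate
7 | 2,2,6-trimethyl-4H-1,3-dioxin-4-one | CC1=CC(=O)OC(C)(C)O1 | starting material
8 | lithium 2,2-dimethyl-6-methylidene-6H-1,3-dioxin-4-olate (lithium dienolate of 7) | [Li]OC1=CC(=C)OC(C)(C)O1 | intermediate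
9 | 2,2-dimethyl-6-(2-oxopropyl)-4H-1,3-dioxin-4-one | CC(=O)CC1=CC(=O)OC(C)(C)O1 | intermediate
10 | (R)-13-(1H-imidazol-1-yl)-13-oxotridecan-4-yl acetate (acyl imidazolide of 6) | CCC[C@@H](OC(C)=O)CCCCCCCCC(=O)n1ccnc1 | intermediate
11 | dilithium 2,2-dimethyl-6-(2-oxidoprop-2-en-1-ylidene)-6H-1,3-dioxin-4-olate (dianion of 9) | C=C(O[Li])C=C1C=C(O[Li])OC(C)(C)O1 | intermediate
12 | (13R)-1-(2,2-dimethyl-4-oxo-4H-1,3-dioxin-6-yl)-2,4-dioxohexadecan-13-yl acetate | CC1(C)OC(=O)C=C(CC(=O)CC(=O)CCCCCCCC[C@@H](CCC)OC(C)=O)O1 | intermediate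
13 | 6-bromohex-1-ene | C=CCCCCBr | starting material
14 | hex-5-enylmagnesium bromide | C=CCCCC[Mg]Br | intermediate
15 | (R)-undec-10-en-4-ol | CCC[C@@H](O)CCCCCC=C | intermediate
16 | 1,3-bis(benzyloxy)-5-bromobenzene | Brc1cc(OCc2ccccc2)cc(OCc2ccccc2)c1 | starting material
17 | 9-{[(R)-11-(9-borabicyclo[3.3.1]nonan-9-yl)undecan-4-yl]oxy}-9-borabicyclo[3.3.1]nonane (B-alkyl-9-BBN, hydroxyl capped as borinate) | CCC[C@@H](OB1C2CCCC1CCC2)CCCCCCCB1C2CCCC1CCC2 | intermediate
18 | (R)-11-[3,5-bis(benzyloxy)phenyl]undecan-4-ol | CCC[C@@H](O)CCCCCCCc1cc(OCc2ccccc2)cc(OCc2ccccc2)c1 | intermediate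
19 | (R)-13,15,17,19-tetraoxononadec-18-en-4-yl acetate (acyl ketene) | O=C=CC(=O)CC(=O)CC(=O)CCCCCCCC[C@@H](CCC)OC(C)=O | intermediate
20 | (R)-11-[3,5-bis(benzyloxy)phenyl]undecan-4-yl (R)-16-acetoxy-3,5,7-trioxononadecanoate (triketo ester) | CCC[C@H](CCCCCCCCC(=O)CC(=O)CC(=O)CC(=O)O[C@H](CCC)CCCCCCCc1cc(OCc2ccccc2)cc(OCc2ccccc2)c1)OC(C)=O | intermediate
21 | (R)-11-[3,5-bis(benzyloxy)phenyl]undecan-4-yl 6-[(R)-9-acetoxydodecyl]-2,6-dihydroxy-4-oxocyclohex-1-ene-1-carboxylate (aldol adduct, epimers at ring C6) | CCC[C@H](CCCCCCCCC1(O)CC(=O)CC(O)=C1C(=O)O[C@H](CCC)CCCCCCCc1cc(OCc2ccccc2)cc(OCc2ccccc2)c1)OC(C)=O | intermediate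
22 | (R)-11-[3,5-bis(benzyloxy)phenyl]undecan-4-yl 6-[(R)-9-acetoxydodecyl]-2,4-dihydroxybenzoate | CCC[C@H](CCCCCCCCc1cc(O)cc(O)c1C(=O)O[C@H](CCC)CCCCCCCc1cc(OCc2ccccc2)cc(OCc2ccccc2)c1)OC(C)=O | intermediate
23 | (R)-11-[3,5-bis(benzyloxy)phenyl]undecan-4-yl 6-[(R)-9-acetoxydodecyl]-2-hydroxy-4-methoxybenzoate | CCC[C@H](CCCCCCCCc1cc(OC)cc(O)c1C(=O)O[C@H](CCC)CCCCCCCc1cc(OCc2ccccc2)cc(OCc2ccccc2)c1)OC(C)=O | intermediate
24 | 5'-methoxy-integracin A, (R)-11-(3,5-dihydroxyphenyl)undecan-4-yl 6-[(R)-9-acetoxydodecyl]-2-hydroxy-4-methoxybenzoate | CCC[C@H](CCCCCCCCc1cc(OC)cc(O)c1C(=O)O[C@H](CCC)CCCCCCCc1cc(O)cc(O)c1)OC(C)=O | target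

Total step count: 10. Longest linear sequence: 7 steps (steps 1, 2, 3, 5, 8, 9, 10).

**Steps most likely to fail and fallbacks**

Step 8. The ketene may be captured by the C5 enol oxygen of its own chain faster than by the hindered secondary hydroxyl of 18, or the triketo ester may close through oxygen instead of carbon. The fallback sets out from 12 and 18 and comes back at 22; it moves the formation of the ester C–O bond from acyl transfer to an SN2 displacement at the carbinol carbon.
- Compound 12 is heated in toluene at 110 °C with an excess of benzyl alcohol, a small primary alcohol that should outrun the internal enol, and is then treated with Et3N and HCl as in step 8. Via 19, benzyl (R)-16-acetoxy-3,5,7-trioxononadecanoate F1 and benzyl 6-[(R)-9-acetoxydodecyl]-2,6-dihydroxy-4-oxocyclohex-1-ene-1-carboxylate F2 this should give benzyl 6-[(R)-9-acetoxydodecyl]-2,4-dihydroxybenzoate F3.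
- Hydrogenolysis (H2, Pd/C, EtOAc) should free 6-[(R)-9-acetoxydodecyl]-2,4-dihydroxybenzoic acid F4.
- Alcohol 18 is inverted by a Mitsunobu reaction with 4-nitrobenzoic acid (PPh3, DIAD, THF) to (S)-11-[3,5-bis(benzyloxy)phenyl]undecan-4-yl 4-nitrobenzoate F5, and methanolysis (K2CO3, MeOH) gives (S)-11-[3,5-bis(benzyloxy)phenyl]undecan-4-ol F6.
- Mitsunobu esterification of F4 with F6 (PPh3, DIAD, toluene, 0 °C) is chemoselective for the carboxylic acid over the two phenols and proceeds with inversion (S to R); it should give 22.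

Step 5. Proton transfer from imidazole or from the product to the dianion, O-acylation, or attack of the excess dianion on the remote acetate may erode the C-acylation. The fallback sets out from 6 and 7 and comes back at 12; it replaces the strongly basic dianion by a magnesium-mediated C-acylation of a β-keto ester followed by decarboxylation.
- Acid 6 is converted (oxalyl chloride, DMF cat., CH2Cl2) into (R)-13-chloro-13-oxotridecan-4-yl acetate F7.
- Dienolate 8, made from 7 as in step 4, is acylated with allyl 3-chloro-3-oxopropanoate to allyl 4-(2,2-dimethyl-4-oxo-4H-1,3-dioxin-6-yl)-3-oxobutanoate F8.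
- F8 and F7 with MgCl2 and pyridine in CH2Cl2 at 0 °C should give, by acylation of the magnesium enolate at the carbon between ketone and ester, allyl (R)-12-acetoxy-2-[2-(2,2-dimethyl-4-oxo-4H-1,3-dioxin-6-yl)acetyl]-3-oxopentadecanoate F9.
- Pd(PPh3)4 (zerovalent palladium, catalytic) and morpholine in THF remove the allyl group to (R)-12-acetoxy-2-[2-(2,2-dimethyl-4-oxo-4H-1,3-dioxin-6-yl)acetyl]-3-oxopentadecanoic acid F10, which loses CO2 in the flask and gives 12.

Step 7. The free hydroxyl of 15 consumes borane, and slow transmetallation of the alkylborane or β-hydride elimination from the alkylpalladium intermediate may give reduced or isomerised chain instead of coupling. The fallback sets out from 16 and 2 and comes back at 18; the aryl–alkyl bond is made by copper-catalysed Grignard alkylation before the carbinol exists.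
- Bromide 16 is converted (Mg, THF) into 3,5-bis(benzyloxy)phenylmagnesium bromide F11.
- F11 is coupled with an excess of 1,6-dibromohexane under Li2CuCl4 catalysis (THF, 0 °C) to 1,3-bis(benzyloxy)-5-(6-bromohexyl)benzene F12.
- Its Grignard reagent 6-[3,5-bis(benzyloxy)phenyl]hexylmagnesium bromide F13 (Mg, THF) opens 2 at the CH2 terminus under CuBr·SMe2 catalysis as in step 6 and should give 18 with the R configuration of 2 unchanged.

**Further compounds**

F1 | step 8 | benzyl (R)-16-acetoxy-3,5,7-trioxononadecanoate | CCC[C@H](CCCCCCCCC(=O)CC(=O)CC(=O)CC(=O)OCc1ccccc1)OC(C)=O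
F2 | step 8 | benzyl 6-[(R)-9-acetoxydodecyl]-2,6-dihydroxy-4-oxocyclohex-1-ene-1-carboxylate | CCC[C@H](CCCCCCCCC1(O)CC(=O)CC(O)=C1C(=O)OCc1ccccc1)OC(C)=O
F3 | step 8 | benzyl 6-[(R)-9-acetoxydodecyl]-2,4-dihydroxybenzoate | CCC[C@H](CCCCCCCCc1cc(O)cc(O)c1C(=O)OCc1ccccc1)OC(C)=O
F4 | step 8 | 6-[(R)-9-acetoxydodecyl]-2,4-dihydroxybenzoic acid | CCC[C@H](CCCCCCCCc1cc(O)cc(O)c1C(=O)O)OC(C)=O
F5 | step 8 | (S)-11-[3,5-bis(benzyloxy)phenyl]undecan-4-yl 4-nitrobenzoate | CCC[C@H](OC(=O)c1ccc(cc1)[N+](=O)[O-])CCCCCCCc1cc(OCc2ccccc2)cc(OCc2ccccc2)c1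
F6 | step 8 | (S)-11-[3,5-bis(benzyloxy)phenyl]undecan-4-ol | CCC[C@H](O)CCCCCCCc1cc(OCc2ccccc2)cc(OCc2ccccc2)c1
F7 | step 5 | (R)-13-chloro-13-oxotridecan-4-yl acetate | CCC[C@@H](OC(C)=O)CCCCCCCCC(Cl)=O
F8 | step 5 | allyl 4-(2,2-dimethyl-4-oxo-4H-1,3-dioxin-6-yl)-3-oxobutanoate | C=CCOC(=O)CC(=O)CC1=CC(=O)OC(C)(C)O1
F9 | step 5 | allyl (R)-12-acetoxy-2-[2-(2,2-dimethyl-4-oxo-4H-1,3-dioxin-6-yl)acetyl]-3-oxopentadecanoate | C=CCOC(=O)C(C(=O)CC1=CC(=O)OC(C)(C)O1)C(=O)CCCCCCCC[C@@H](CCC)OC(C)=O
F10 | step 5 | (R)-12-acetoxy-2-[2-(2,2-dimethyl-4-oxo-4H-1,3-dioxin-6-yl)acetyl]-3-oxopentadecanoic acid | OC(=O)C(C(=O)CC1=CC(=O)OC(C)(C)O1)C(=O)CCCCCCCC[C@@H](CCC)OC(C)=O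
F11 | step 7 | 3,5-bis(benzyloxy)phenylmagnesium bromide | Br[Mg]c1cc(OCc2ccccc2)cc(OCc2ccccc2)c1
F12 | step 7 | 1,3-bis(benzyloxy)-5-(6-bromohexyl)benzene | BrCCCCCCc1cc(OCc2ccccc2)cc(OCc2ccccc2)c1
F13 | step 7 | 6-[3,5-bis(benzyloxy)phenyl]hexylmagnesium bromide | Br[Mg]CCCCCCc1cc(OCc2ccccc2)cc(OCc2ccccc2)c1
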